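The numbers in the tables were generated by integration with made-up constants.

In a stirred vessel of constant volume, Qa and Ej give Vy over the catalyst Ul, with Rx in the charge beside them. Here are the runs so far and the two flasks to call.

the same everywhere: Qa 0.80 M

| flask | Ej | Rx | Ul | remark | time |
|---|---|---|---|---|---|
| blue | 0.50 M (in portions, 4) | 0.080 M | 0.80 mM | run made earlier; portions every 5.0 min |  |
| red | 0.77 M (in portions, 4) | 0.080 M | 0.80 mM | run made earlier; portions every 5.0 min |  |
| green | 0.88 M (in portions, 4) | 0.080 M | 1.1 mM | run made earlier; portions every 5.0 min |  |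
| larch | 0.600 M | 0.0800 M | 3.0 mM | everything together at the start | 6.0 h |
| cedar | 0.880 M (in portions, 4) | 0.0800 M | 0.80 mM | the portions of Ej follow each other after 5.0 min, the first at the start | 6.0 h |

- blue (time / h: Vy / %): 0.250: 7; 0.417: 12; 0.833: 30; 1.50: 48; 3.00: 61
- red (time / h: Vy / %): 0.667: 35; 1.33: 66; 2.00: 80; 2.50: 82; 3.00: 91
- green (time / h: Vy / %): 0.250: 11; 0.833: 59; 1.33: 81; 2.00: 88; 3.00: 91

(standard deviation of a reading: 2 percentage points)

* the winner by amount of Vy, in percent of the Qa charged; "neither" if no more than 2 percentage points parts them (larch / cedar / neither)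
* how much Vy is there at the end, in percent of the Qa charged: larch
* how much Vy is there at the end, in percent of the Qa charged: cedar

- what was read earlier has a scatter of 2 percentage points, one standard deviation

Climb the time scales of these runs. First rung, the charging: the last Ej portion is in by 0.250 h, when green reads 11%, far below its 91% at 3.00 h, so in green the charging is over before most of the turnover. Second rung, the turnover: red, at 0.80 mM of Ul, reads 80% by 2.00 h. Top rung, the clock: larch and cedar get 6.0 h, twice the 3.00 h at which red and green both read 91%, and larch carries more Ul than red. On that rung I expect the charges, not the clock, to set the end.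

Blue reads 61% with Ej at 62.5% of the Qa charge, so I take Ej as the limiting reagent there, one Vy per Ej. Red and green, at 96.2% and 110%, both read 91% at 3.00 h, and I read that as each Rx taking one Qa away from Vy. Call the crossing 90.0%, one minus the Rx charge per Qa charge: the Ej charge per Qa charge at which control of the end passes from Ej to Rx. Given ample time and one Qa lost per Rx, I reckon Vy to end at the Ej fraction below it and at the crossing above it.

Larch: Ej per Qa is 75.0%, below 90.0%, so I reckon Vy at 75.0%.

Cedar: Ej per Qa is 110%, above 90.0% by 20 percentage points, so I reckon Vy at 90.0%.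

The forecast names cedar, with larch at 73% (68% to 75%) and cedar at 92% (87% to 97%); of its ceiling it says “perhaps because Rx (10% of Qa) ties up Qa”. Its larch stands below mine and its cedar above.

The flask gives cedar: larch 75.0%, cedar 90.0%.

    Ej.Qa.Ul → Ux + Ty (k = 137 min⁻¹)
    Ty → Ul + Vy (k = 30.6 min⁻¹)
    Qa + Ul → Qa.Ul (k = 185 L mol⁻¹ min⁻¹)
    Ej + Qa.Ul ⇌ Ej.Qa.Ul (K = 80.7 L mol⁻¹, k = 31.2 L mol⁻¹ min⁻¹)
    Qa + Rx → Qa.Rx (k = 0.175 L mol⁻¹ min⁻¹)

In cedar, which ends at the crossing of 90.0%, Rx has a half-life of 0.0825 h by its step with Qa, with Qa held at its charge, while half of the Vy turnover up to 6.0 h is done by 0.818 h, a time ten times as long. By 0.250 h cedar's Qa.Rx stands at 8.47% of the Qa charged beside 11.3% of Vy, and it ends at 9.99% beside 90.0%.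

Now take a neighbour of cedar with 0.20 M of Rx: the crossing falls to 75.0%, Ej per Qa stays above it at 110%, so Vy should end at the crossing. The computed flask ends at 75.2%.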